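**Numbering.** Flavanone numbering is used throughout: ring C = O1, C2, C3, C4(=O), C4a, C8a; ring A = C4a, C5–C8, C8a; ring B = C1'–C6'. Compounds 1–15 are defined in the steps and in the compound list; 15 is the target.

## The problem

- The target 15 is a (2S)-flavanone. Ring A carries 5,7-(OH)2 and prenyl groups at C6 and C8; ring B is joined through C1' to C2 and carries 2',4'-(OH)2 and a prenyl group at C3'.
- C2 is the only stereocenter, so nothing in the molecule can control it; it must be set by a chiral catalyst or reagent.
- C2 is also labile. It is the β-carbon of a β-aryloxy ketone, so base opens ring C by retro-oxa-Michael reaction to the achiral 2'-hydroxychalcone. The 2'- and 4'-OH groups of ring B also assist heterolysis of the C2–O1 bond. Any route that passes through the chalcone, or treats the flavanone roughly after C2 is set, gives racemic material.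
- Each prenyl group sits on a carbon flanked by two oxygens (C6 between O5 and O7, C8 between O7 and O1, C3' between O2' and O4'). Ring A is hexasubstituted. Electrophilic prenylation of an assembled flavanone would not be selective: ring B would react at C5', and O-alkylation and over-alkylation compete.
- A prenyl group ortho to a free phenol closes to a 2,2-dimethylchroman under strong acid, is reduced under hydrogenolysis and reacts with electrophilic halogen. Benzyl ethers, strong Lewis acids and iodine-based oxidations are therefore excluded.
- The feature that makes the key step possible is the O1–C2(H)–C3H2–C4(=O) unit of ring C. It is the 1,4-adduct of the ring-B carbon C1' to the C2=C3–C4=O vinylogous ester of a flat, achiral chromone whose C2 carries only hydrogen.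
- A second helpful feature is local symmetry. Ring A comes from a 3,5-diprenyl-phloroacetophenone with two equivalent ortho-OH groups. Ring B comes from a 2-prenylresorcinol unit whose C4 and C6 are equivalent. No regiochemical question therefore arises in either half.

## Retrosynthesis

**15 ⇒ 14 (O–CH2OMe bonds).** The four phenols are unveiled last from the tetrakis(MOM) ether 14. MOM is chosen over benzyl, allyl or silyl because it is the directing group for both lithiations of the ring-B fragment, and because it survives butyllithium, base and the Rh catalyst. It is removed by dilute methanolic acid, conditions under which a flavanone is far more stable at C2 than in base. No skeletal bond is cut. The forward reaction must exchange the acetals faster than a prenyl group closes onto a liberated phenol or the C2–O1 bond ionises.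

**14 ⇒ 6 + 13 (C2–C1', key disconnection).** This cut is preferred to its neighbours O1–C2 (chalcone cyclisation) and C2–H/C3–H (flavone reduction). It is the one bond that joins the two halves and also carries the stereocenter. The forward reaction, asymmetric 1,4-arylation of chromone 6 by boronic acid 13, never passes through a chalcone. Both precursors are achiral, configurationally inert and roughly half the size of 14. The forward step needs Re-face delivery of the aryl group to C2, 1,4- rather than 1,2-addition, and protonation of the Rh enolate before ring C can open.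

**6 ⇒ 4 (O1–C2 and C2–C3).** C2 is a one-carbon unit from DMF dimethyl acetal. Condensation at the acetyl group of 4 gives enaminone 5, whose single free ortho-OH closes ring C with loss of dimethylamine. The alternative of prenylating a preformed 5,7-dihydroxychromone would give C6/C8 mixtures. The forward reaction is a standard cyclocondensation that must leave the MOM ethers intact.

**4 ⇒ 3 (two O–MOM bonds).** The three hydroxyls of 3 are differentiated by the chelate to the acetyl group: the chelated ortho-OH stays free. Because 3 is symmetric, protection of the 4-OH and either ortho-OH gives the same compound 4.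

**3 ⇒ 1 + 2 (C3–CH2 and C5–CH2).** The two prenyl groups are introduced by C-alkylation of phloroacetophenone 1 with prenyl bromide 2. The only two free ring positions of 1 are equivalent, and both are the doubly oxygen-flanked carbons that become C6 and C8. One step from two commodity chemicals is accepted here in exchange for moderate chemoselectivity.

**13 ⇒ 10 ⇒ 8 ⇒ 7 (C1'–B, then C3'–CH2).** Both bonds are made by directed ortho-metalation. In 8 the most acidic position is C2, between the two OMOM groups, which is exactly where the target has its ring-B prenyl group (giving 10 via aryllithium 9). In 10 the next lithiation goes ortho to one OMOM group at C4 (= C6 by symmetry), which is exactly C1' (giving 13 via 11 and 12). The substitution pattern of ring B thus follows the innate order of lithiation of resorcinol bis-MOM ether 8, made from resorcinol 7.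

## Roads not taken

**Alternative 1:** Cut O1–C2. The forward key step is a catalytic asymmetric intramolecular oxa-Michael cyclisation of the 2'-hydroxychalcone A1, reached by Claisen–Schmidt condensation of the two prenylated halves. This is the obvious, biomimetic route. It is rejected for three reasons:
- A 2',6'-dihydroxychalcone cyclises without a catalyst, so a racemic background reaction competes.
- The catalytic enantioselective versions with close precedent need an activating α-ester on the enone (one more C–C bond and a decarboxylation) or give modest selectivity on plain chalcones.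
- The ring closure is the microscopic reverse of the racemisation pathway, so C2 would be formed under the conditions that erase it.

The chosen plan needs the same effort to prepare the halves but sets C2 in an irreversible C–C bond formation.

**Alternative 2:** Cut C2–H/C3–H. The forward key step is an enantioselective conjugate reduction or hydrogenation of the C2=C3 bond of flavone A2. The flavone costs extra steps, since chalcone oxidation with iodine is incompatible with prenyl groups and a Baker–Venkataraman sequence is longer. Hydrogenation catalysts would threaten the three prenyl olefins. C2 of A2 is a β,β-disubstituted, electron-rich acceptor carbon flanked by an ortho-substituted aryl group, and over-reduction to the flavan-4-ol would require a re-oxidation. The chosen plan reaches the same oxidation level directly and forms the inter-ring bond in the same step.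

**Alternative 3:** Cut the three aryl–prenyl bonds last. The forward key step is a triple aromatic Claisen rearrangement of the (2S)-flavanone tris(1,1-dimethylallyl) ether A3, which would deliver prenyl to C6, C8 and C3' and free three phenols without reagents. It is rejected for four reasons:
- The chelated, hindered 5-OH cannot reasonably be converted into a tertiary allylic ether.
- The 7-O group can migrate to C6 or C8, and rearrangement to an occupied position followed by Cope shift would place a 1,1-dimethylallyl group at C8.
- The labile flavanone would be heated while its phenols are being liberated.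
- An enantioselective synthesis of the unprenylated flavanone core would still be needed, so the step count grows.

Key step: step 7

**Assumption:** the (S)-configured biaryl bisphosphine is taken to deliver the aryl group to the Re face of C2, by analogy with (S)-BINAP-type ligands giving (S)-3-arylcyclohexanones. If a trial on an unprenylated model pair shows the opposite sense, the (R)-ligand is used and nothing else changes.

## Route

Step 1
Reactants: 1 2,4,6-trihydroxyacetophenone; 2 prenyl bromide (1-bromo-3-methylbut-2-ene)
Product: 3 1-[2,4,6-trihydroxy-3,5-bis(3-methylbut-2-en-1-yl)phenyl]ethan-1-one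
Conditions: 2 (2.1 equiv), 10% aq. KOH, 0 °C
Reagents that add atoms: none
Why: C-alkylation of the ambident phloroacetophenone phenoxide in water (biomimetic C-prenylation of an acylphloroglucinol); the only free ring carbons C3 and C5 are equivalent, and stoichiometry and low temperature should hold the reaction at the dialkylated stage.

Step 2
Reactants: 3 1-[2,4,6-trihydroxy-3,5-bis(3-methylbut-2-en-1-yl)phenyl]ethan-1-one
Product: 4 1-[2-hydroxy-4,6-bis(methoxymethoxy)-3,5-bis(3-methylbut-2-en-1-yl)phenyl]ethan-1-one
Conditions: MOMCl (2.3 equiv), i-Pr2NEt, CH2Cl2, 0 °C to rt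
Reagents that add atoms: chloromethyl methyl ether, COCCl
Why: O-alkylation under amine base leaves the hydroxyl chelated to the acetyl group untouched; by the symmetry of 3 only one bis-ether with a chelated OH exists.

Step 3
Reactants: 4 1-[2-hydroxy-4,6-bis(methoxymethoxy)-3,5-bis(3-methylbut-2-en-1-yl)phenyl]ethan-1-one
Product: 6 5,7-bis(methoxymethoxy)-6,8-bis(3-methylbut-2-en-1-yl)-4H-chromen-4-one, via enaminone 5 (not isolated)
Conditions: Me2NCH(OMe)2, toluene, 90 °C; then AcOH, 60 °C
Reagents that add atoms: N,N-dimethylformamide dimethyl acetal, COC(OC)N(C)C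
Why: Enaminone formation at the acetyl CH3 followed by intramolecular oxa-Michael addition of the free ortho-OH and loss of dimethylamine (standard enaminone chromone synthesis); acetic acid is too weak to cleave the MOM ethers or to cyclise a prenyl group.

Step 4
Reactants: 7 resorcinol
Product: 8 1,3-bis(methoxymethoxy)benzene
Conditions: NaH, MOMCl, DMF, 0 °C to rt
Reagents that add atoms: chloromethyl methyl ether, COCCl
Why: Williamson-type acetalisation of both phenoxides; it installs the groups that direct both later lithiations.

Step 5
Reactants: 8 1,3-bis(methoxymethoxy)benzene; 2 prenyl bromide (1-bromo-3-methylbut-2-ene)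
Product: 10 1,3-bis(methoxymethoxy)-2-(3-methylbut-2-en-1-yl)benzene, via aryllithium 9 (not isolated)
Conditions: n-BuLi, TMEDA, THF, 0 °C; then CuBr·SMe2 (10 mol %), 2, −78 °C to rt
Reagents that add atoms: none
Why: Directed ortho-metalation at C2, the position activated by both OMOM groups, then copper-catalysed allylic substitution at the primary carbon of prenyl bromide, which gives the linear prenyl group.

Step 6
Reactants: 10 1,3-bis(methoxymethoxy)-2-(3-methylbut-2-en-1-yl)benzene
Product: 13 [2,4-bis(methoxymethoxy)-3-(3-methylbut-2-en-1-yl)phenyl]boronic acid, via aryllithium 11 (not isolated), via lithium triisopropoxyborate 12 (not isolated)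
Conditions: n-BuLi, TMEDA, THF, −20 to 0 °C; B(Oi-Pr)3, −78 °C to rt; aq. NH4Cl
Reagents that add atoms: triisopropyl borate, CC(C)OB(OC(C)C)OC(C)C; water, O
Why: Second directed ortho-metalation ortho to one OMOM group (C4 and C6 are equivalent, the same lithiation that is used to formylate this arene), borate trapping and mild hydrolysis; the weakly acidic work-up spares the MOM ethers and limits protodeboronation.

Step 7
Reactants: 6 5,7-bis(methoxymethoxy)-6,8-bis(3-methylbut-2-en-1-yl)-4H-chromen-4-one; 13 [2,4-bis(methoxymethoxy)-3-(3-methylbut-2-en-1-yl)phenyl]boronic acid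
Product: 14 (2S)-2-[2,4-bis(methoxymethoxy)-3-(3-methylbut-2-en-1-yl)phenyl]-5,7-bis(methoxymethoxy)-6,8-bis(3-methylbut-2-en-1-yl)-2,3-dihydro-4H-chromen-4-one
Conditions: [RhCl(C2H4)2]2 (2.5 mol %), (S)-MeO-F12-BIPHEP (5.5 mol %), aq. KOH (20 mol %), 13 (3 equiv, in portions), toluene/H2O 10:1, 40 °C
Reagents that add atoms: none
Why: KOH turns the Rh–Cl precatalyst into Rh–OH, which transmetalates with 13 to an aryl–Rh(I) bisphosphine complex; the C2=C3 bond of 6 coordinates, the aryl group migrates to C2 to leave a Rh oxa-π-allyl (enolate) over C3–C4–O, and water protonates it to release 14 and Rh–OH. The closest known reaction type is the Rh(I)/chiral bisphosphine-catalysed asymmetric 1,4-addition of arylboronic acids to chromones (Hayashi–Miyaura reaction), a direct route to 2-arylchroman-4-ones. No ring is closed: ring C is already present in 6 and only changes from a flat 4-pyranone to the stereogenic dihydropyranone. The single new stereocenter C2 is set by the ligand alone, since both partners are achiral: the (S)-biaryl bisphosphine should expose the Re face of C2 (O1 > C3 > H clockwise) to the migrating aryl group, the same face that gives (S)-3-arylcyclohexanones, and Re-face arylation corresponds to 2S. 1,4- over 1,2-addition is secured by the soft aryl–Rh species and by the C4 carbonyl being a vinylogous ester flanked by the 5-OMOM group, while C2 carries only H and is remote from the 8-prenyl group. Protonation of the Rh enolate has to outrun β-oxygen elimination of O1, which would open ring C to a chalcone and erase C2; the water-rich two-phase medium, the mild temperature and the electron-poor ligand favour protonation. The three prenyl groups are trisubstituted, unactivated olefins that do not insert into aryl–Rh and the MOM ethers are inert; 13 is used in excess because an ortho-alkoxy arylboronic acid protodeboronates in competition.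

Step 8
Reactants: 14 (2S)-2-[2,4-bis(methoxymethoxy)-3-(3-methylbut-2-en-1-yl)phenyl]-5,7-bis(methoxymethoxy)-6,8-bis(3-methylbut-2-en-1-yl)-2,3-dihydro-4H-chromen-4-one
Product: 15 (2S)-2-[2,4-dihydroxy-3-(3-methylbut-2-en-1-yl)phenyl]-5,7-dihydroxy-6,8-bis(3-methylbut-2-en-1-yl)-2,3-dihydro-4H-chromen-4-one
Conditions: HCl (ca. 1 M) in MeOH/THF, 35 °C, followed closely; aq. NaHCO3 quench at 0 °C
Reagents that add atoms: none
Why: Acid-catalysed acetal exchange with methanol removes all four MOM groups (the peri 5-OMOM first); dilute acid at low temperature should be slower at protonating a trisubstituted olefin or ionising C2–O1 than at cleaving a mixed acetal, and no base that could open ring C is present, so C2 should be retained.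

## Compound list

1 | 2,4,6-trihydroxyacetophenone | CC(=O)c1c(O)cc(O)cc1O | starting material
2 | prenyl bromide (1-bromo-3-methylbut-2-ene) | CC(C)=CCBr | starting material
3 | 1-[2,4,6-trihydroxy-3,5-bis(3-methylbut-2-en-1-yl)phenyl]ethan-1-one | CC(=O)c1c(O)c(CC=C(C)C)c(O)c(CC=C(C)C)c1O | intermediate
4 | 1-[2-hydroxy-4,6-bis(methoxymethoxy)-3,5-bis(3-methylbut-2-en-1-yl)phenyl]ethan-1-one | CC(=O)c1c(O)c(CC=C(C)C)c(OCOC)c(CC=C(C)C)c1OCOC | intermediate
5 | (2E)-3-(dimethylamino)-1-[2-hydroxy-4,6-bis(methoxymethoxy)-3,5-bis(3-methylbut-2-en-1-yl)phenyl]prop-2-en-1-one | CN(C)/C=C/C(=O)c1c(O)c(CC=C(C)C)c(OCOC)c(CC=C(C)C)c1OCOC | intermediate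
6 | 5,7-bis(methoxymethoxy)-6,8-bis(3-methylbut-2-en-1-yl)-4H-chromen-4-one | O=c1ccoc2c(CC=C(C)C)c(OCOC)c(CC=C(C)C)c(OCOC)c12 | intermediate
7 | resorcinol | Oc1cccc(O)c1 | starting material
8 | 1,3-bis(methoxymethoxy)benzene | COCOc1cccc(OCOC)c1 | intermediate
9 | [2,6-bis(methoxymethoxy)phenyl]lithium | [Li]c1c(OCOC)cccc1OCOC | intermediate
10 | 1,3-bis(methoxymethoxy)-2-(3-methylbut-2-en-1-yl)benzene | COCOc1cccc(OCOC)c1CC=C(C)C | intermediate
11 | [2,4-bis(methoxymethoxy)-3-(3-methylbut-2-en-1-yl)phenyl]lithium | [Li]c1ccc(OCOC)c(CC=C(C)C)c1OCOC | intermediate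
12 | lithium [2,4-bis(methoxymethoxy)-3-(3-methylbut-2-en-1-yl)phenyl]tri(propan-2-yloxy)borate | [Li+].CC(C)O[B-](OC(C)C)(OC(C)C)c1ccc(OCOC)c(CC=C(C)C)c1OCOC | intermediate
13 | [2,4-bis(methoxymethoxy)-3-(3-methylbut-2-en-1-yl)phenyl]boronic acid | OB(O)c1ccc(OCOC)c(CC=C(C)C)c1OCOC | intermediate
14 | (2S)-2-[2,4-bis(methoxymethoxy)-3-(3-methylbut-2-en-1-yl)phenyl]-5,7-bis(methoxymethoxy)-6,8-bis(3-methylbut-2-en-1-yl)-2,3-dihydro-4H-chromen-4-one | CC(C)=CCc1c(OCOC)ccc([C@@H]2CC(=O)c3c(OCOC)c(CC=C(C)C)c(OCOC)c(CC=C(C)C)c3O2)c1OCOC | intermediate
15 | (2S)-2-[2,4-dihydroxy-3-(3-methylbut-2-en-1-yl)phenyl]-5,7-dihydroxy-6,8-bis(3-methylbut-2-en-1-yl)-2,3-dihydro-4H-chromen-4-one | CC(C)=CCc1c(O)ccc([C@@H]2CC(=O)c3c(O)c(CC=C(C)C)c(O)c(CC=C(C)C)c3O2)c1O | target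

## Step count and risks

Total steps: 8. Longest linear sequence: 5 (steps 1, 2, 3, 7, 8 from 1; or steps 4, 5, 6, 7, 8 from 7).

**Step 7 (key step).**
- Risk: slow transmetalation and insertion with a hindered ortho-alkoxy arylboronic acid and an electron-rich, fully substituted chromone, so that protodeboronation of 13 consumes the nucleophile. A second risk is erosion of enantiomeric purity by ring opening, either β-oxygen elimination from the Rh enolate or hydroxide-mediated retro-oxa-Michael reaction of 14.
- Fallback (sets out from 10 and 4, returns at 14): 10 is lithiated as in step 6 and 11 is quenched with DMF to give 2,4-bis(methoxymethoxy)-3-(3-methylbut-2-en-1-yl)benzaldehyde F1. Claisen–Schmidt condensation of F1 with 4 (KOH, EtOH) gives the 2'-hydroxychalcone F2, and NaOAc in refluxing EtOH closes it to the racemic flavanone F3. Kinetic resolution of F3 by asymmetric transfer hydrogenation follows (Cp*RhCl[(R,R)-TsDPEN], HCO2H/Et3N, taken slightly past half conversion). By the tetralone model this should reduce the 2R ketone to the cis-(2R,4R)-flavan-4-ol F4 and leave 14, which is separated by chromatography; the catalyst antipode is used if the sense proves opposite.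

**Step 1.**
- Risk: loss of chemoselectivity in the alkylation of a triply ambident phenoxide: O-prenylation, stopping at the mono-C-prenyl stage, and geminal or triple C-alkylation with dearomatisation.
- Fallback (sets out from 1, returns at 3): allyl bromide and K2CO3 in acetone give 1-[2-hydroxy-4,6-bis(prop-2-en-1-yloxy)phenyl]ethan-1-one F5. Heating F5 (N,N-diethylaniline, 190 °C) effects a double aromatic Claisen rearrangement to 1-[2,4,6-trihydroxy-3,5-di(prop-2-en-1-yl)phenyl]ethan-1-one F6. This is regioconvergent: the 6-O-allyl group can reach only C5 directly or C3 by Cope shift from a blocked C5, so every pathway ends with allyl groups on C3 and C5. Double cross-metathesis of F6 with 2-methylbut-2-ene (second-generation Ru carbene catalyst, 40 °C) gives 3.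

**Step 8.**
- Risk: acid-promoted closure of a prenyl group onto a freshly liberated ortho-phenol (2,2-dimethylchroman formation), and partial racemisation by acid-assisted ionisation of the C2–O1 bond once the 2'- and 4'-OH groups are free.
- Fallback (sets out from 14, returns at 15): cleavage is moved from Brønsted-acid acetal hydrolysis to Lewis-acid silyl transfer. TMSOTf and 2,2'-bipyridyl in CH2Cl2 at 0 °C should convert the four aryl MOM ethers into the (2S)-tetrakis(trimethylsilyl) ether F7, which is hydrolysed with water at neutral pH to 15.

**Step 3.**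
- Risk: O-methylation of the free phenol by the formamide acetal, or partial loss of the peri MOM group during the acid-promoted ring closure, giving mixtures.
- Fallback (sets out from 4, returns at 6): Claisen formylation of 4 with ethyl formate and NaH in THF gives, after neutral work-up, the cyclic hemiacetal 2-hydroxy-5,7-bis(methoxymethoxy)-6,8-bis(3-methylbut-2-en-1-yl)chroman-4-one F8. F8 is dehydrated under basic conditions (MsCl, Et3N, 0 °C) to 6.

## Further compounds

F1 | step 7 | 2,4-bis(methoxymethoxy)-3-(3-methylbut-2-en-1-yl)benzaldehyde | O=Cc1ccc(OCOC)c(CC=C(C)C)c1OCOC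
F2 | step 7 | (2E)-3-[2,4-bis(methoxymethoxy)-3-(3-methylbut-2-en-1-yl)phenyl]-1-[2-hydroxy-4,6-bis(methoxymethoxy)-3,5-bis(3-methylbut-2-en-1-yl)phenyl]prop-2-en-1-one | O=C(/C=C/c1ccc(OCOC)c(CC=C(C)C)c1OCOC)c1c(O)c(CC=C(C)C)c(OCOC)c(CC=C(C)C)c1OCOC
F3 | step 7 | rac-2-[2,4-bis(methoxymethoxy)-3-(3-methylbut-2-en-1-yl)phenyl]-5,7-bis(methoxymethoxy)-6,8-bis(3-methylbut-2-en-1-yl)-2,3-dihydro-4H-chromen-4-one | CC(C)=CCc1c(OCOC)ccc(C2CC(=O)c3c(OCOC)c(CC=C(C)C)c(OCOC)c(CC=C(C)C)c3O2)c1OCOC
F4 | step 7 | (2R,4R)-2-[2,4-bis(methoxymethoxy)-3-(3-methylbut-2-en-1-yl)phenyl]-5,7-bis(methoxymethoxy)-6,8-bis(3-methylbut-2-en-1-yl)-3,4-dihydro-2H-chromen-4-ol | CC(C)=CCc1c(OCOC)ccc([C@H]2C[C@@H](O)c3c(OCOC)c(CC=C(C)C)c(OCOC)c(CC=C(C)C)c3O2)c1OCOC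
F5 | step 1 | 1-[2-hydroxy-4,6-bis(prop-2-en-1-yloxy)phenyl]ethan-1-one | CC(=O)c1c(O)cc(OCC=C)cc1OCC=C
F6 | step 1 | 1-[2,4,6-trihydroxy-3,5-di(prop-2-en-1-yl)phenyl]ethan-1-one | CC(=O)c1c(O)c(CC=C)c(O)c(CC=C)c1O
F7 | step 8 | (2S)-2-[3-(3-methylbut-2-en-1-yl)-2,4-bis(trimethylsilyloxy)phenyl]-6,8-bis(3-methylbut-2-en-1-yl)-5,7-bis(trimethylsilyloxy)-2,3-dihydro-4H-chromen-4-one | CC(C)=CCc1c(O[Si](C)(C)C)ccc([C@@H]2CC(=O)c3c(O[Si](C)(C)C)c(CC=C(C)C)c(O[Si](C)(C)C)c(CC=C(C)C)c3O2)c1O[Si](C)(C)C
F8 | step 3 | 2-hydroxy-5,7-bis(methoxymethoxy)-6,8-bis(3-methylbut-2-en-1-yl)-2,3-dihydro-4H-chromen-4-one | OC1CC(=O)c2c(OCOC)c(CC=C(C)C)c(OCOC)c(CC=C(C)C)c2O1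
A1 | alternative 1 | (2E)-3-[2,4-dihydroxy-3-(3-methylbut-2-en-1-yl)phenyl]-1-[2,4,6-trihydroxy-3,5-bis(3-methylbut-2-en-1-yl)phenyl]prop-2-en-1-one | O=C(/C=C/c1ccc(O)c(CC=C(C)C)c1O)c1c(O)c(CC=C(C)C)c(O)c(CC=C(C)C)c1O
A2 | alternative 2 | 2-[2,4-bis(methoxymethoxy)-3-(3-methylbut-2-en-1-yl)phenyl]-5,7-bis(methoxymethoxy)-6,8-bis(3-methylbut-2-en-1-yl)-4H-chromen-4-one | O=c1cc(-c2ccc(OCOC)c(CC=C(C)C)c2OCOC)oc2c(CC=C(C)C)c(OCOC)c(CC=C(C)C)c(OCOC)c12
A3 | alternative 3 | (2S)-2-{4-hydroxy-2-[(2-methylbut-3-en-2-yl)oxy]phenyl}-5,7-bis[(2-methylbut-3-en-2-yl)oxy]-2,3-dihydro-4H-chromen-4-one | C=CC(C)(C)Oc1cc(O)ccc1[C@@H]1CC(=O)c2c(OC(C)(C)C=C)cc(OC(C)(C)C=C)cc2O1
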